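**Retrosynthetic overview**

- Ring locants: C1 (propyl-bearing), O2, C3 (ester C=O), C4 … C26, N27, C28 (amide C=O). The strategy rests on the α-acyloxy carboxamide unit O2–C1(propyl)–C28(=O)–N27H inside the 28-membered depsi-lactam ring, which is the signature of a Passerini reaction of butanal, the C3 acid and a C26 isocyanide.
- The open chain C3–C26 is cut at C16=C17 (Julia–Kocienski) into an eastern C3–C16 sulfone and a western C17–C26 enal.
- Eastern half: C7=C8 by Wittig reaction, C11–C12 by acyl Sonogashira coupling. Western half: C22–C23 by anti-selective allylboration, C19–C20 by B-alkyl Suzuki coupling of an enol triflate.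
- There is only one ring; it is closed last, when butanal is stitched between the two chain ends.

Key step: step 29

Assumption (remark on the chemistry): for the three reagent-controlled steps whose sense rests on a facial model — (DHQD)2AQN in step 1, (+)-Ipc2BH in step 17 and (R)-TRIP in step 29 — the antipode written is the one taken to give the required sense; each is to be confirmed on a test run and replaced by its mirror-image or pseudoenantiomeric form if needed, with nothing else changed.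

**Route**

Step 1
Reactants: 1 meso-2,4-dimethylglutaric anhydride
Product: 2 (2R,4S)-5-methoxy-2,4-dimethyl-5-oxopentanoic acid
Conditions: (DHQD)2AQN (10 mol %), MeOH (10 equiv), Et2O, −40 °C
Reagents that add atoms: methanol, CO
Why: Cinchona-alkaloid-catalysed desymmetrising methanolysis of a meso anhydride; the catalyst picks one of the two enantiotopic carbonyl groups, so C4 and C6 are fixed together (ester end = C3, acid end = future C7).

Step 2
Reactants: 2 (2R,4S)-5-methoxy-2,4-dimethyl-5-oxopentanoic acid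
Product: 3 methyl (2S,4R)-5-(ethylsulfanyl)-2,4-dimethyl-5-oxopentanoate
Conditions: EtSH, DCC, DMAP (5 mol %), CH2Cl2, 0 °C to rt
Reagents that add atoms: ethanethiol, CCS
Why: Steglich-type thioesterification of the free acid marks the C7 carbonyl for chemoselective reduction beside the untouched methyl ester.

Step 3
Reactants: 3 methyl (2S,4R)-5-(ethylsulfanyl)-2,4-dimethyl-5-oxopentanoate
Product: 4 methyl (2S,4R)-2,4-dimethyl-5-oxopentanoate
Conditions: Et3SiH, 10 % Pd/C, acetone, rt
Reagents that add atoms: none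
Why: Fukuyama reduction; zerovalent palladium inserts into the C–S bond and the silane delivers hydride, giving the aldehyde under neutral conditions that spare the ester and the α-stereocentre.

Step 4
Reactants: 4 methyl (2S,4R)-2,4-dimethyl-5-oxopentanoate
Product: 5 (4Z,6R,8S)-9-methoxy-6,8-dimethyl-9-oxonon-4-enoic acid
Conditions: (3-carboxypropyl)triphenylphosphonium bromide, NaN(SiMe3)2 (2 equiv per salt), THF, −78 to 0 °C; then 4, −78 °C to rt; 1 M HCl
Reagents that add atoms: (3-carboxypropyl)triphenylphosphonium bromide, OC(=O)CCC[P+](c1ccccc1)(c1ccccc1)c1ccccc1.[Br-]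
Why: Wittig reaction of a non-stabilised carboxylate ylide adds C8–C11 and should favour the Z alkene (geometry irrelevant, as it is hydrogenated in step 13); adding the aldehyde cold to the preformed ylide limits epimerisation at C6.

Step 5
Reactants: 6 (4R)-4-benzyl-3-butanoyl-1,3-oxazolidin-2-one
Product: 7 (4R)-4-benzyl-3-[(2S)-2-ethylpent-4-ynoyl]-1,3-oxazolidin-2-one
Conditions: NaN(SiMe3)2, THF, −78 °C; propargyl bromide, −78 to −40 °C
Reagents that add atoms: propargyl bromide, C#CCBr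
Why: Evans alkylation; the chelated Z-sodium enolate is alkylated on the face opposite the benzyl group, which sets C15 as (S) and brings C12–C14.

Step 6
Reactants: 7 (4R)-4-benzyl-3-[(2S)-2-ethylpent-4-ynoyl]-1,3-oxazolidin-2-one
Product: 8 (2S)-2-ethylpent-4-yn-1-ol
Conditions: LiBH4, MeOH (1 equiv), Et2O, 0 °C
Reagents that add atoms: none
Why: Reductive cleavage of the N-acyl oxazolidinone with LiBH4 gives the primary alcohol without touching the stereocentre or the alkyne.

Step 7
Reactants: 8 (2S)-2-ethylpent-4-yn-1-ol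
Product: 9 5-{[(2S)-2-ethylpent-4-yn-1-yl]sulfanyl}-1-phenyl-1H-tetrazole
Conditions: 1-phenyl-1H-tetrazole-5-thiol, PPh3, DIAD, THF, 0 °C to rt
Reagents that add atoms: 1-phenyl-1H-tetrazole-5-thiol, Sc1nnnn1-c1ccccc1
Why: Mitsunobu thioetherification; the alkoxyphosphonium ion of the primary alcohol is displaced by the thiolate and the stereocentre is not involved.

Step 8
Reactants: 9 5-{[(2S)-2-ethylpent-4-yn-1-yl]sulfanyl}-1-phenyl-1H-tetrazole
Product: 10 5-{[(2S)-2-ethylpent-4-yn-1-yl]sulfonyl}-1-phenyl-1H-tetrazole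
Conditions: (NH4)6Mo7O24·4H2O (10 mol %), 30 % H2O2, EtOH, 0 °C to rt
Reagents that add atoms: hydrogen peroxide, OO
Why: Molybdate-catalysed peroxide oxidation of the sulfide to the sulfone; the terminal alkyne and the tetrazole are inert to it.

Step 9
Reactants: 5 (4Z,6R,8S)-9-methoxy-6,8-dimethyl-9-oxonon-4-enoic acid
Product: 11 methyl (2S,4R,5Z)-9-chloro-2,4-dimethyl-9-oxonon-5-enoate
Conditions: (COCl)2 (1.2 equiv), DMF (cat.), CH2Cl2, 0 °C to rt; evaporation, used crude
Reagents that add atoms: oxalyl chloride, ClC(=O)C(=O)Cl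
Why: Vilsmeier-type acid chloride formation; the activated carbonyl (C11) has no α-stereocentre, so nothing can epimerise.

Step 10
Reactants: 11 methyl (2S,4R,5Z)-9-chloro-2,4-dimethyl-9-oxonon-5-enoate; 10 5-{[(2S)-2-ethylpent-4-yn-1-yl]sulfonyl}-1-phenyl-1H-tetrazole
Product: 12 methyl (2S,4R,5Z,13S)-13-ethyl-2,4-dimethyl-9-oxo-14-[(1-phenyl-1H-tetrazol-5-yl)sulfonyl]tetradec-5-en-10-ynoate
Conditions: PdCl2(PPh3)2 (2 mol %), CuI (4 mol %), Et3N (1.2 equiv), THF, rt
Reagents that add atoms: none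
Why: Acyl Sonogashira coupling; the copper acetylide of 10 transmetalates to the acylpalladium chloride and reductive elimination forms the C11–C12 bond of the ynone.

Step 11
Reactants: 12 methyl (2S,4R,5Z,13S)-13-ethyl-2,4-dimethyl-9-oxo-14-[(1-phenyl-1H-tetrazol-5-yl)sulfonyl]tetradec-5-en-10-ynoate
Product: 13 methyl (2S,4R,5Z,9S,13S)-13-ethyl-9-hydroxy-2,4-dimethyl-14-[(1-phenyl-1H-tetrazol-5-yl)sulfonyl]tetradec-5-en-10-ynoate
Conditions: RuCl[(S,S)-TsDPEN](p-cymene) (2 mol %), KOH (2 mol %), i-PrOH, rt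
Reagents that add atoms: none
Why: Noyori asymmetric transfer hydrogenation of an alkynyl ketone; the catalyst differentiates the alkynyl from the alkyl flank and should deliver the (S)-propargylic alcohol at C11 under catalyst control.

Step 12
Reactants: 13 methyl (2S,4R,5Z,9S,13S)-13-ethyl-9-hydroxy-2,4-dimethyl-14-[(1-phenyl-1H-tetrazol-5-yl)sulfonyl]tetradec-5-en-10-ynoate
Product: 14 methyl (2S,4R,5Z,9S,13S)-9-[(tert-butyldimethylsilyl)oxy]-13-ethyl-2,4-dimethyl-14-[(1-phenyl-1H-tetrazol-5-yl)sulfonyl]tetradec-5-en-10-ynoate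
Conditions: TBSCl, imidazole, DMF, rt
Reagents that add atoms: tert-butyldimethylsilyl chloride, CC(C)(C)[Si](C)(C)Cl
Why: Standard silylation of the secondary propargylic alcohol gives an ether that survives base, azide, phosphine and the final acid-catalysed ring closure.

Step 13
Reactants: 14 methyl (2S,4R,5Z,9S,13S)-9-[(tert-butyldimethylsilyl)oxy]-13-ethyl-2,4-dimethyl-14-[(1-phenyl-1H-tetrazol-5-yl)sulfonyl]tetradec-5-en-10-ynoate
Product: 15 methyl (2S,4S,9S,13S)-9-[(tert-butyldimethylsilyl)oxy]-13-ethyl-2,4-dimethyl-14-[(1-phenyl-1H-tetrazol-5-yl)sulfonyl]tetradecanoate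
Conditions: H2 (1 atm), 5 % Pt/C, EtOAc, rt
Reagents that add atoms: none
Why: Heterogeneous hydrogenation saturates alkyne and alkene in one operation; platinum is preferred to palladium because it is far less prone to double-bond migration (which would endanger the allylic C6 centre) and to hydrogenolysis of the propargylic silyl ether (the C6 descriptor changes from R to S by priority only).

Step 14
Reactants: 16 (S)-epichlorohydrin
Product: 17 (2S)-1-chloropent-4-en-2-ol
Conditions: CuI (10 mol %), vinylmagnesium bromide (CH2=CHMgBr), THF, −40 to −20 °C; 1 M HCl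
Reagents that add atoms: vinylmagnesium bromide, C=C[Mg]Br
Why: Copper-catalysed Grignard opening of the epoxide at its unsubstituted carbon; C25 is not touched and keeps the configuration bought with 16.

Step 15
Reactants: 17 (2S)-1-chloropent-4-en-2-ol
Product: 18 tert-butyl{[(2S)-1-chloropent-4-en-2-yl]oxy}dimethylsilane
Conditions: TBSCl, imidazole, DMF, rt
Reagents that add atoms: tert-butyldimethylsilyl chloride, CC(C)(C)[Si](C)(C)Cl
Why: Standard silylation protects O25, which also removes any chance of epoxide re-closure onto the chloride.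

Step 16
Reactants: 18 tert-butyl{[(2S)-1-chloropent-4-en-2-yl]oxy}dimethylsilane
Product: 20 (3S)-3-[(tert-butyldimethylsilyl)oxy]-4-chlorobutanal, via ozonide 19 (not isolated)
Conditions: O3, CH2Cl2, −78 °C; PPh3, −78 °C to rt
Reagents that add atoms: ozone, [O-][O+]=O
Why: Ozonolysis with reductive work-up cleaves the terminal alkene to the C23 aldehyde without affecting the silyl ether or the chloride.

Step 17
Reactants: 20 (3S)-3-[(tert-butyldimethylsilyl)oxy]-4-chlorobutanal
Product: 22 (3R,4S,6S)-6-[(tert-butyldimethylsilyl)oxy]-7-chlorohept-1-ene-3,4-diol, via boron adduct 21 (not isolated)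
Conditions: allenylboronic acid pinacol ester, (+)-Ipc2BH [from (−)-α-pinene], Et2O, −25 to 0 °C; 20, −78 °C; then 30 % H2O2, aq NaHCO3, THF, 0 °C to rt
Reagents that add atoms: allenylboronic acid pinacol ester, C=C=CB1OC(C)(C)C(C)(C)O1; hydrogen peroxide, OO
Why: Anti-selective γ-borylallylboration; hydroboration of the allenylboronate gives the (E)-γ-borylallylborane, which adds through a chair transition state (C22–B anti to C23–O) with the Ipc groups directing attack to the Re face of the aldehyde, and C–B oxidation with retention gives the 22R,23S anti-diol, the bicarbonate buffer avoiding displacement of the chloride.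

Step 18
Reactants: 22 (3R,4S,6S)-6-[(tert-butyldimethylsilyl)oxy]-7-chlorohept-1-ene-3,4-diol
Product: 23 (3R,4S,6S)-3,4,6-tris[(tert-butyldimethylsilyl)oxy]-7-chlorohept-1-ene
Conditions: TBSOTf (2.5 equiv), 2,6-lutidine, CH2Cl2, −78 to 0 °C
Reagents that add atoms: tert-butyldimethylsilyl trifluoromethanesulfonate, CC(C)(C)[Si](C)(C)OS(=O)(=O)C(F)(F)F
Why: Silyl triflate with a hindered base is reactive enough to silylate both hydroxyls of a vicinal diol.

Step 19
Reactants: 24 methyl 4-methoxyacetoacetate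
Product: 25 methyl (2E)-4-methoxy-3-{[(trifluoromethyl)sulfonyl]oxy}but-2-enoate
Conditions: Tf2O, 25 % aq Me4NOH, hexanes, 5 °C
Reagents that add atoms: trifluoromethanesulfonic anhydride, O=S(=O)(OS(=O)(=O)C(F)(F)F)C(F)(F)F
Why: Enol triflation of a β-keto ester through its non-chelated tetramethylammonium enolate should give the E enol triflate (OTf trans to the ester), the geometry that later places C20 trans to C17.

Step 20
Reactants: 23 (3R,4S,6S)-3,4,6-tris[(tert-butyldimethylsilyl)oxy]-7-chlorohept-1-ene; 25 methyl (2E)-4-methoxy-3-{[(trifluoromethyl)sulfonyl]oxy}but-2-enoate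
Product: 27 methyl (2Z,6R,7S,9S)-6,7,9-tris[(tert-butyldimethylsilyl)oxy]-10-chloro-3-(methoxymethyl)dec-2-enoate, via alkylborane 26 (not isolated)
Conditions: 9-BBN (1.5 equiv), THF, rt; then 25, PdCl2(dppf) (5 mol %), AsPh3 (5 mol %), 3 M aq Cs2CO3, DMF, rt
Reagents that add atoms: none
Why: Anti-Markovnikov hydroboration followed by B-alkyl Suzuki–Miyaura coupling forms C19–C20 with retention of the enol-triflate geometry (the descriptor becomes Z by priority only); the primary chloride is inert to the palladium catalyst at rt.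

Step 21
Reactants: 27 methyl (2Z,6R,7S,9S)-6,7,9-tris[(tert-butyldimethylsilyl)oxy]-10-chloro-3-(methoxymethyl)dec-2-enoate
Product: 28 (2Z,6R,7S,9S)-6,7,9-tris[(tert-butyldimethylsilyl)oxy]-10-chloro-3-(methoxymethyl)dec-2-en-1-ol
Conditions: i-Bu2AlH (2.5 equiv), CH2Cl2, −78 °C; aq KNaC4H4O6
Reagents that add atoms: none
Why: 1,2-Reduction of the enoate with i-Bu2AlH gives the allylic alcohol without conjugate reduction or attack on the chloride.

Step 22
Reactants: 28 (2Z,6R,7S,9S)-6,7,9-tris[(tert-butyldimethylsilyl)oxy]-10-chloro-3-(methoxymethyl)dec-2-en-1-ol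
Product: 29 (2Z,6R,7S,9S)-6,7,9-tris[(tert-butyldimethylsilyl)oxy]-10-chloro-3-(methoxymethyl)dec-2-enal
Conditions: MnO2, CH2Cl2, rt
Reagents that add atoms: none
Why: Selective allylic oxidation with MnO2 gives the enal under neutral conditions that should not isomerise the trisubstituted alkene.

Step 23
Reactants: 15 methyl (2S,4S,9S,13S)-9-[(tert-butyldimethylsilyl)oxy]-13-ethyl-2,4-dimethyl-14-[(1-phenyl-1H-tetrazol-5-yl)sulfonyl]tetradecanoate; 29 (2Z,6R,7S,9S)-6,7,9-tris[(tert-butyldimethylsilyl)oxy]-10-chloro-3-(methoxymethyl)dec-2-enal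
Product: 30 methyl (2S,4S,9S,13S,14E,16Z,20R,21S,23S)-9,20,21,23-tetrakis[(tert-butyldimethylsilyl)oxy]-24-chloro-13-ethyl-17-(methoxymethyl)-2,4-dimethyltetracosa-14,16-dienoate
Conditions: 15, KN(SiMe3)2 (1.05 equiv), DME, −78 °C, 30 min; then 29, −78 °C to rt
Reagents that add atoms: none
Why: Julia–Kocienski olefination; the metalated phenyltetrazolyl sulfone adds to the enal, Smiles rearrangement and loss of SO2 and tetrazololate give the diene, the potassium counter-ion in DME favouring the E C16=C17 bond, and premetalation with one equivalent of base leaves the ester α-proton and the enal γ-protons alone.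

Step 24
Reactants: 30 methyl (2S,4S,9S,13S,14E,16Z,20R,21S,23S)-9,20,21,23-tetrakis[(tert-butyldimethylsilyl)oxy]-24-chloro-13-ethyl-17-(methoxymethyl)-2,4-dimethyltetracosa-14,16-dienoate
Product: 31 the 24-azido analogue of 30 (N3 in place of Cl at C26 of the ring numbering)
Conditions: NaN3 (3 equiv), NaI (0.2 equiv), DMF, 70 °C
Reagents that add atoms: sodium azide, [Na+].[N-]=[N+]=[N-]
Why: Iodide-assisted SN2 displacement of the primary chloride by azide introduces N27; the C25 centre is adjacent but not involved.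

Step 25
Reactants: 31 the 24-azido ester
Product: 33 the 24-amino analogue of 30, via iminophosphorane 32 (not isolated)
Conditions: PMe3, THF, rt; then H2O, 40 °C
Reagents that add atoms: none
Why: Staudinger reduction; the phosphine adds to the azide, N2 is lost and the iminophosphorane is hydrolysed, leaving diene, ester and silyl ethers untouched.

Step 26
Reactants: 33 the 24-amino ester
Product: 34 the 24-formamido analogue of 30
Conditions: 2,2,2-trifluoroethyl formate, THF, rt
Reagents that add atoms: 2,2,2-trifluoroethyl formate, O=COCC(F)(F)F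
Why: N-Formylation of the primary amine with an activated formate ester brings the carbon that becomes C28.

Step 27
Reactants: 34 the 24-formamido ester
Product: 35 the 24-isocyano analogue of 30
Conditions: POCl3, Et3N, CH2Cl2, −30 to 0 °C
Reagents that add atoms: none
Why: Dehydration of a secondary formamide to the isocyanide with POCl3 in excess amine base, conditions that stay basic and so spare the silyl ethers and the diene.

Step 28
Reactants: 35 the 24-isocyano ester
Product: 36 potassium carboxylate of the C3 acid (24-isocyano chain, all four hydroxyls as TBS ethers)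
Conditions: KOSiMe3 (2 equiv), THF, rt; evaporation, stored cold under argon
Reagents that add atoms: potassium trimethylsilanolate, [K+].[O-][Si](C)(C)C
Why: Anhydrous silanolate cleavage of the methyl ester gives the carboxylate under non-aqueous, weakly basic conditions that should leave the isocyanide, the silyl ethers and the C4 centre intact; the salt is kept because the free isocyano acid is not meant to be stored.

Step 29
Reactants: 36 potassium carboxylate of the isocyano acid; 37 butanal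
Product: 40 tetra-TBS macrocycle (11,22,23,25-tetra-O-TBS ether of 41), via free isocyano acid 38 (not isolated), via cyclic imidate 39 (not isolated)
Conditions: 36 in CH2Cl2 washed with cold aq NaH2PO4 (pH 4.5), dried (Na2SO4); syringe pump (20 h) into 37 (30 equiv), (R)-TRIP [(R)-3,3'-bis(2,4,6-triisopropylphenyl)-1,1'-binaphthyl-2,2'-diyl hydrogen phosphate, 20 mol %], CH2Cl2 (final concentration at most 1 mM), 0 °C to rt
Reagents that add atoms: none
Why: Proposed new method: the chiral phosphoric acid hydrogen-bonds the C3 carboxylic acid and butanal, isocyanide carbon C28 of 38 adds to the aldehyde carbon C1, the nitrilium ion is captured by its own carboxylate to give imidate 39, and an irreversible Mumm O-to-O acyl shift then gives the α-acyloxy amide. The closest known reaction types are the intermolecular Passerini three-component reaction under chiral phosphoric acid catalysis and isocyanide-based multicomponent macrocyclisations of substrates carrying both an acid and an isocyanide; a catalyst-controlled version that closes a large ring from a tethered acid and isocyanide is not established. The single ring closes end to end when the carboxylate oxygen attacks the nitrilium carbon (27-membered imidate) and is enlarged by one atom to the 28-membered depsi-lactam during the acyl shift, which runs through a five-membered transition state. The new C1 stereocentre (S) results from attack on the Re face of butanal under control of the phosphoric acid, C4 and C25 acting only as remote matched or mismatched influences, and a C1 epimer, if formed, would be removed by chromatography. The step needs ring closure to outrun oligomerisation and needs Re-face selectivity: slow addition at very low standing concentration into a large excess of cheap, volatile butanal serves the first, and the substrate helps because every hydroxyl is silylated (O25 could otherwise trap the nitrilium as an oxazoline), both termini are unhindered, and the acid next to C4 is never activated as an acyl donor, so C4 cannot epimerise.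

Step 30
Reactants: 40 tetra-TBS macrocycle
Product: 41 CNP0221503.1
Conditions: HF·pyridine, pyridine, THF, 0 °C to rt
Reagents that add atoms: none
Why: Fluoride-mediated global desilylation under pyridine-buffered conditions should remove all four TBS groups while sparing the α-acyloxy amide, the allylic methyl ether and the diene.

**Compound list**

1 | meso-2,4-dimethylglutaric anhydride [(3R,5S)-3,5-dimethyloxane-2,6-dione] | C[C@@H]1C[C@H](C)C(=O)OC1=O | starting material
2 | (2R,4S)-5-methoxy-2,4-dimethyl-5-oxopentanoic acid | COC(=O)[C@@H](C)C[C@@H](C)C(=O)O | intermediate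
3 | methyl (2S,4R)-5-(ethylsulfanyl)-2,4-dimethyl-5-oxopentanoate | COC(=O)[C@@H](C)C[C@@H](C)C(=O)SCC | intermediate
4 | methyl (2S,4R)-2,4-dimethyl-5-oxopentanoate | COC(=O)[C@@H](C)C[C@@H](C)C=O | intermediate
5 | (4Z,6R,8S)-9-methoxy-6,8-dimethyl-9-oxonon-4-enoic acid (C3–C11) | COC(=O)[C@@H](C)C[C@@H](C)/C=C\CCC(=O)O | intermediate
6 | (4R)-4-benzyl-3-butanoyl-1,3-oxazolidin-2-one | CCCC(=O)N1[C@H](Cc2ccccc2)COC1=O | starting material
7 | (4R)-4-benzyl-3-[(2S)-2-ethylpent-4-ynoyl]-1,3-oxazolidin-2-one | C#CC[C@H](CC)C(=O)N1[C@H](Cc2ccccc2)COC1=O | intermediate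
8 | (2S)-2-ethylpent-4-yn-1-ol | C#CC[C@H](CC)CO | intermediate
9 | 5-{[(2S)-2-ethylpent-4-yn-1-yl]sulfanyl}-1-phenyl-1H-tetrazole | C#CC[C@H](CC)CSc1nnnn1-c1ccccc1 | intermediate
10 | 5-{[(2S)-2-ethylpent-4-yn-1-yl]sulfonyl}-1-phenyl-1H-tetrazole (C12–C16) | C#CC[C@H](CC)CS(=O)(=O)c1nnnn1-c1ccccc1 | intermediate
11 | methyl (2S,4R,5Z)-9-chloro-2,4-dimethyl-9-oxonon-5-enoate | COC(=O)[C@@H](C)C[C@@H](C)/C=C\CCC(Cl)=O | intermediate
12 | methyl (2S,4R,5Z,13S)-13-ethyl-2,4-dimethyl-9-oxo-14-[(1-phenyl-1H-tetrazol-5-yl)sulfonyl]tetradec-5-en-10-ynoate | COC(=O)[C@@H](C)C[C@@H](C)/C=C\CCC(=O)C#CC[C@H](CC)CS(=O)(=O)c1nnnn1-c1ccccc1 | intermediate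
13 | methyl (2S,4R,5Z,9S,13S)-13-ethyl-9-hydroxy-2,4-dimethyl-14-[(1-phenyl-1H-tetrazol-5-yl)sulfonyl]tetradec-5-en-10-ynoate | COC(=O)[C@@H](C)C[C@@H](C)/C=C\CC[C@H](O)C#CC[C@H](CC)CS(=O)(=O)c1nnnn1-c1ccccc1 | intermediate
14 | methyl (2S,4R,5Z,9S,13S)-9-[(tert-butyldimethylsilyl)oxy]-13-ethyl-2,4-dimethyl-14-[(1-phenyl-1H-tetrazol-5-yl)sulfonyl]tetradec-5-en-10-ynoate | COC(=O)[C@@H](C)C[C@@H](C)/C=C\CC[C@H](O[Si](C)(C)C(C)(C)C)C#CC[C@H](CC)CS(=O)(=O)c1nnnn1-c1ccccc1 | intermediate
15 | methyl (2S,4S,9S,13S)-9-[(tert-butyldimethylsilyl)oxy]-13-ethyl-2,4-dimethyl-14-[(1-phenyl-1H-tetrazol-5-yl)sulfonyl]tetradecanoate (eastern sulfone C3–C16) | COC(=O)[C@@H](C)C[C@@H](C)CCCC[C@H](O[Si](C)(C)C(C)(C)C)CCC[C@H](CC)CS(=O)(=O)c1nnnn1-c1ccccc1 | intermediate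
16 | (S)-epichlorohydrin [(2S)-2-(chloromethyl)oxirane] | ClC[C@@H]1CO1 | starting material
17 | (2S)-1-chloropent-4-en-2-ol | C=CC[C@H](O)CCl | intermediate
18 | tert-butyl{[(2S)-1-chloropent-4-en-2-yl]oxy}dimethylsilane | C=CC[C@H](O[Si](C)(C)C(C)(C)C)CCl | intermediate
19 | 3-{(2S)-2-[(tert-butyldimethylsilyl)oxy]-3-chloropropyl}-1,2,4-trioxolane (ozonide) | C1(C[C@H](O[Si](C)(C)C(C)(C)C)CCl)OCOO1 | intermediate
20 | (3S)-3-[(tert-butyldimethylsilyl)oxy]-4-chlorobutanal | O=CC[C@H](O[Si](C)(C)C(C)(C)C)CCl | intermediate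
21 | allylboration adduct: (3R,4S,6S)-6-(TBS-oxy)-7-chlorohept-1-ene with pinacolboryl on C3 and bis(isopinocampheyl)boryloxy on C4 | C=C[C@@H](B1OC(C)(C)C(C)(C)O1)[C@@H](OB([C@H]2C[C@H]3C[C@@H]([C@@H]2C)C3(C)C)[C@H]2C[C@H]3C[C@@H]([C@@H]2C)C3(C)C)C[C@H](O[Si](C)(C)C(C)(C)C)CCl | intermediate
22 | (3R,4S,6S)-6-[(tert-butyldimethylsilyl)oxy]-7-chlorohept-1-ene-3,4-diol | C=C[C@@H](O)[C@@H](O)C[C@H](O[Si](C)(C)C(C)(C)C)CCl | intermediate
23 | (3R,4S,6S)-3,4,6-tris[(tert-butyldimethylsilyl)oxy]-7-chlorohept-1-ene (C20–C26) | C=C[C@@H](O[Si](C)(C)C(C)(C)C)[C@@H](O[Si](C)(C)C(C)(C)C)C[C@H](O[Si](C)(C)C(C)(C)C)CCl | intermediate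
24 | methyl 4-methoxyacetoacetate (methyl 4-methoxy-3-oxobutanoate) | COCC(=O)CC(=O)OC | starting material
25 | methyl (2E)-4-methoxy-3-{[(trifluoromethyl)sulfonyl]oxy}but-2-enoate | COC(=O)/C=C(\COC)OS(=O)(=O)C(F)(F)F | intermediate
26 | 9-[(3R,4S,6S)-3,4,6-tris(TBS-oxy)-7-chloroheptyl]-9-borabicyclo[3.3.1]nonane | B1(CC[C@@H](O[Si](C)(C)C(C)(C)C)[C@@H](O[Si](C)(C)C(C)(C)C)C[C@H](O[Si](C)(C)C(C)(C)C)CCl)C2CCCC1CCC2 | intermediate
27 | methyl (2Z,6R,7S,9S)-6,7,9-tris[(tert-butyldimethylsilyl)oxy]-10-chloro-3-(methoxymethyl)dec-2-enoate | COC(=O)/C=C(\COC)CC[C@@H](O[Si](C)(C)C(C)(C)C)[C@@H](O[Si](C)(C)C(C)(C)C)C[C@H](O[Si](C)(C)C(C)(C)C)CCl | intermediate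
28 | (2Z,6R,7S,9S)-6,7,9-tris[(tert-butyldimethylsilyl)oxy]-10-chloro-3-(methoxymethyl)dec-2-en-1-ol | OC/C=C(\COC)CC[C@@H](O[Si](C)(C)C(C)(C)C)[C@@H](O[Si](C)(C)C(C)(C)C)C[C@H](O[Si](C)(C)C(C)(C)C)CCl | intermediate
29 | (2Z,6R,7S,9S)-6,7,9-tris[(tert-butyldimethylsilyl)oxy]-10-chloro-3-(methoxymethyl)dec-2-enal (western enal C17–C26) | O=C/C=C(\COC)CC[C@@H](O[Si](C)(C)C(C)(C)C)[C@@H](O[Si](C)(C)C(C)(C)C)C[C@H](O[Si](C)(C)C(C)(C)C)CCl | intermediate
30 | methyl (2S,4S,9S,13S,14E,16Z,20R,21S,23S)-9,20,21,23-tetrakis[(tert-butyldimethylsilyl)oxy]-24-chloro-13-ethyl-17-(methoxymethyl)-2,4-dimethyltetracosa-14,16-dienoate | COC(=O)[C@@H](C)C[C@@H](C)CCCC[C@H](O[Si](C)(C)C(C)(C)C)CCC[C@H](CC)/C=C/C=C(\COC)CC[C@@H](O[Si](C)(C)C(C)(C)C)[C@@H](O[Si](C)(C)C(C)(C)C)C[C@H](O[Si](C)(C)C(C)(C)C)CCl | intermediate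
31 | 24-azido analogue of 30 | COC(=O)[C@@H](C)C[C@@H](C)CCCC[C@H](O[Si](C)(C)C(C)(C)C)CCC[C@H](CC)/C=C/C=C(\COC)CC[C@@H](O[Si](C)(C)C(C)(C)C)[C@@H](O[Si](C)(C)C(C)(C)C)C[C@H](O[Si](C)(C)C(C)(C)C)CN=[N+]=[N-] | intermediate
32 | 24-[(trimethyl-λ5-phosphanylidene)amino] analogue of 30 (iminophosphorane) | COC(=O)[C@@H](C)C[C@@H](C)CCCC[C@H](O[Si](C)(C)C(C)(C)C)CCC[C@H](CC)/C=C/C=C(\COC)CC[C@@H](O[Si](C)(C)C(C)(C)C)[C@@H](O[Si](C)(C)C(C)(C)C)C[C@H](O[Si](C)(C)C(C)(C)C)CN=P(C)(C)C | intermediate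
33 | 24-amino analogue of 30 | COC(=O)[C@@H](C)C[C@@H](C)CCCC[C@H](O[Si](C)(C)C(C)(C)C)CCC[C@H](CC)/C=C/C=C(\COC)CC[C@@H](O[Si](C)(C)C(C)(C)C)[C@@H](O[Si](C)(C)C(C)(C)C)C[C@H](O[Si](C)(C)C(C)(C)C)CN | intermediate
34 | 24-formamido analogue of 30 | COC(=O)[C@@H](C)C[C@@H](C)CCCC[C@H](O[Si](C)(C)C(C)(C)C)CCC[C@H](CC)/C=C/C=C(\COC)CC[C@@H](O[Si](C)(C)C(C)(C)C)[C@@H](O[Si](C)(C)C(C)(C)C)C[C@H](O[Si](C)(C)C(C)(C)C)CNC=O | intermediate
35 | 24-isocyano analogue of 30 | COC(=O)[C@@H](C)C[C@@H](C)CCCC[C@H](O[Si](C)(C)C(C)(C)C)CCC[C@H](CC)/C=C/C=C(\COC)CC[C@@H](O[Si](C)(C)C(C)(C)C)[C@@H](O[Si](C)(C)C(C)(C)C)C[C@H](O[Si](C)(C)C(C)(C)C)C[N+]#[C-] | intermediate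
36 | potassium (2S,4S,9S,13S,14E,16Z,20R,21S,23S)-9,20,21,23-tetrakis[(tert-butyldimethylsilyl)oxy]-13-ethyl-24-isocyano-17-(methoxymethyl)-2,4-dimethyltetracosa-14,16-dienoate | [K+].[O-]C(=O)[C@@H](C)C[C@@H](C)CCCC[C@H](O[Si](C)(C)C(C)(C)C)CCC[C@H](CC)/C=C/C=C(\COC)CC[C@@H](O[Si](C)(C)C(C)(C)C)[C@@H](O[Si](C)(C)C(C)(C)C)C[C@H](O[Si](C)(C)C(C)(C)C)C[N+]#[C-] | intermediate
37 | butanal | CCCC=O | starting material
38 | free isocyano acid corresponding to 36 | OC(=O)[C@@H](C)C[C@@H](C)CCCC[C@H](O[Si](C)(C)C(C)(C)C)CCC[C@H](CC)/C=C/C=C(\COC)CC[C@@H](O[Si](C)(C)C(C)(C)C)[C@@H](O[Si](C)(C)C(C)(C)C)C[C@H](O[Si](C)(C)C(C)(C)C)C[N+]#[C-] | intermediate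
39 | 27-membered cyclic O-acyl imidate, ring C28(=N27)–O–C3(=O)–C4…C26, with a (1S)-1-hydroxybutyl group on C28 | CCC[C@H](O)C1OC(=O)[C@@H](C)C[C@@H](C)CCCC[C@H](O[Si](C)(C)C(C)(C)C)CCC[C@H](CC)/C=C/C=C(\COC)CC[C@@H](O[Si](C)(C)C(C)(C)C)[C@@H](O[Si](C)(C)C(C)(C)C)C[C@H](O[Si](C)(C)C(C)(C)C)CN=1 | intermediate
40 | (1S,4S,6S,11S,15S,16E,18Z,22R,23S,25S)-11,22,23,25-tetrakis[(tert-butyldimethylsilyl)oxy]-15-ethyl-19-(methoxymethyl)-4,6-dimethyl-1-propyl-2-oxa-27-azacyclooctacosa-16,18-diene-3,28-dione (ring locants of the overview) | CCC[C@@H]1OC(=O)[C@@H](C)C[C@@H](C)CCCC[C@H](O[Si](C)(C)C(C)(C)C)CCC[C@H](CC)/C=C/C=C(\COC)CC[C@@H](O[Si](C)(C)C(C)(C)C)[C@@H](O[Si](C)(C)C(C)(C)C)C[C@H](O[Si](C)(C)C(C)(C)C)CNC1=O | intermediate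
41 | CNP0221503.1: (1S,4S,6S,11S,15S,16E,18Z,22R,23S,25S)-15-ethyl-11,22,23,25-tetrahydroxy-19-(methoxymethyl)-4,6-dimethyl-1-propyl-2-oxa-27-azacyclooctacosa-16,18-diene-3,28-dione (ring locants of the overview) | CCC[C@@H]1OC(=O)[C@@H](C)C[C@@H](C)CCCC[C@H](O)CCC[C@H](CC)/C=C/C=C(\COC)CC[C@@H](O)[C@@H](O)C[C@H](O)CNC1=O | target

**Totals**

Total step count: 30.
Longest linear sequence: 17 steps (from 1 through steps 1–4, 9–13 and 23–30 to 41).

**Steps most likely to fail**

1. Step 29 (Proposed new method). Oligomerisation may outrun ring closure, facial control at C1 may be weak or mismatched with the chain stereocentres, or the isocyanide may be hydrated by the acid catalyst. Fallback with known chemistry, setting out from amine 33 and returning at macrocycle 40: 33 is coupled with (S)-2-hydroxypentanoic acid (EDC·HCl, HOBt, CH2Cl2), which brings C1 with its configuration already fixed and forms the N27–C28 amide, giving the hydroxy amide methyl ester F1. The ester is cleaved with Me3SnOH (1,2-dichloroethane, 80 °C) to the seco acid F2. Yamaguchi macrolactonisation (2,4,6-trichlorobenzoyl chloride, Et3N, THF; slow addition to DMAP in toluene at high dilution) then closes the O2–C3 ester with retention at C1 and gives 40.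

2. Step 23. The E/Z ratio at C16=C17 may be poor because the acceptor is an enal, and the base may also attack the ester α-position. Fallback by reversed-polarity Horner–Wadsworth–Emmons olefination, setting out from alcohol 8, acid chloride 11 and allylic alcohol 28 and returning at 30:
 - Alcohol 8 is protected (4-methoxybenzyl trichloroacetimidate, cat. camphorsulfonic acid) as the 4-methoxybenzyl ether F3.
 - F3 is carried through the chemistry of steps 10–13: acyl Sonogashira coupling with 11 to the ynone F4, transfer hydrogenation to the (S)-propargylic alcohol F5, silylation to the TBS ether F6, and hydrogenation over Pt/C to the saturated ether F7.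
 - DDQ (CH2Cl2, pH 7 buffer) releases the primary alcohol F8, and Dess–Martin periodinane gives the C16 aldehyde F9.
 - In parallel, 28 is converted with CBr4 and PPh3 into the allylic bromide F10 and with P(OEt)3 (Arbuzov reaction, 90 °C) into the diethyl phosphonate F11.
 - The lithium anion of F11 (LiN(SiMe3)2, THF, −78 °C) and F9 should then give the E C16=C17 alkene, that is 30.

3. Step 17. Equilibration of the borylallylborane to its E isomer may be incomplete (syn diol), reagent control over the β-silyloxy aldehyde may be insufficient, or the chloride may be displaced by an alkoxide during the oxidation. Fallback setting out from aldehyde 20 and returning at diol 22: 20 is treated with the (S,S)-diisopropyl tartrate ester of (E)-γ-[(cyclohexyloxy)dimethylsilyl]allylboronic acid (4 Å sieves, toluene, −78 °C; the tartrate antipode that attacks the Re face), which should give the anti β-hydroxy allylsilane F12. Tamao–Fleming oxidation of the C–Si bond with retention (H2O2, KF, KHCO3, THF/MeOH) then gives 22.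

**Further compounds**

F1 | step 29 | methyl ester of the open chain carrying the N27 amide of (2S)-2-hydroxypentanoic acid (all four chain hydroxyls as TBS ethers) | COC(=O)[C@@H](C)C[C@@H](C)CCCC[C@H](O[Si](C)(C)C(C)(C)C)CCC[C@H](CC)/C=C/C=C(\COC)CC[C@@H](O[Si](C)(C)C(C)(C)C)[C@@H](O[Si](C)(C)C(C)(C)C)C[C@H](O[Si](C)(C)C(C)(C)C)CNC(=O)[C@@H](O)CCC
F2 | step 29 | seco acid: free C3 carboxylic acid of F1 | OC(=O)[C@@H](C)C[C@@H](C)CCCC[C@H](O[Si](C)(C)C(C)(C)C)CCC[C@H](CC)/C=C/C=C(\COC)CC[C@@H](O[Si](C)(C)C(C)(C)C)[C@@H](O[Si](C)(C)C(C)(C)C)C[C@H](O[Si](C)(C)C(C)(C)C)CNC(=O)[C@@H](O)CCC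
F3 | step 23 | 1-({[(2S)-2-ethylpent-4-yn-1-yl]oxy}methyl)-4-methoxybenzene | C#CC[C@H](CC)COCc1ccc(OC)cc1
F4 | step 23 | methyl (2S,4R,5Z,13S)-13-ethyl-14-[(4-methoxybenzyl)oxy]-2,4-dimethyl-9-oxotetradec-5-en-10-ynoate | COC(=O)[C@@H](C)C[C@@H](C)/C=C\CCC(=O)C#CC[C@H](CC)COCc1ccc(OC)cc1
F5 | step 23 | methyl (2S,4R,5Z,9S,13S)-13-ethyl-9-hydroxy-14-[(4-methoxybenzyl)oxy]-2,4-dimethyltetradec-5-en-10-ynoate | COC(=O)[C@@H](C)C[C@@H](C)/C=C\CC[C@H](O)C#CC[C@H](CC)COCc1ccc(OC)cc1
F6 | step 23 | methyl (2S,4R,5Z,9S,13S)-9-[(tert-butyldimethylsilyl)oxy]-13-ethyl-14-[(4-methoxybenzyl)oxy]-2,4-dimethyltetradec-5-en-10-ynoate | COC(=O)[C@@H](C)C[C@@H](C)/C=C\CC[C@H](O[Si](C)(C)C(C)(C)C)C#CC[C@H](CC)COCc1ccc(OC)cc1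
F7 | step 23 | methyl (2S,4S,9S,13S)-9-[(tert-butyldimethylsilyl)oxy]-13-ethyl-14-[(4-methoxybenzyl)oxy]-2,4-dimethyltetradecanoate | COC(=O)[C@@H](C)C[C@@H](C)CCCC[C@H](O[Si](C)(C)C(C)(C)C)CCC[C@H](CC)COCc1ccc(OC)cc1
F8 | step 23 | methyl (2S,4S,9S,13S)-9-[(tert-butyldimethylsilyl)oxy]-13-ethyl-14-hydroxy-2,4-dimethyltetradecanoate | COC(=O)[C@@H](C)C[C@@H](C)CCCC[C@H](O[Si](C)(C)C(C)(C)C)CCC[C@H](CC)CO
F9 | step 23 | methyl (2S,4S,9S,13S)-9-[(tert-butyldimethylsilyl)oxy]-13-ethyl-2,4-dimethyl-14-oxotetradecanoate | COC(=O)[C@@H](C)C[C@@H](C)CCCC[C@H](O[Si](C)(C)C(C)(C)C)CCC[C@H](CC)C=O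
F10 | step 23 | (2Z,6R,7S,9S)-1-bromo-6,7,9-tris[(tert-butyldimethylsilyl)oxy]-10-chloro-3-(methoxymethyl)dec-2-ene | BrC/C=C(\COC)CC[C@@H](O[Si](C)(C)C(C)(C)C)[C@@H](O[Si](C)(C)C(C)(C)C)C[C@H](O[Si](C)(C)C(C)(C)C)CCl
F11 | step 23 | diethyl [(2Z,6R,7S,9S)-6,7,9-tris[(tert-butyldimethylsilyl)oxy]-10-chloro-3-(methoxymethyl)dec-2-en-1-yl]phosphonate | CCOP(=O)(OCC)C/C=C(\COC)CC[C@@H](O[Si](C)(C)C(C)(C)C)[C@@H](O[Si](C)(C)C(C)(C)C)C[C@H](O[Si](C)(C)C(C)(C)C)CCl
F12 | step 17 | (3R,4S,6S)-6-[(tert-butyldimethylsilyl)oxy]-7-chloro-3-[(cyclohexyloxy)dimethylsilyl]hept-1-en-4-ol | C=C[C@@H]([Si](C)(C)OC1CCCCC1)[C@@H](O)C[C@H](O[Si](C)(C)C(C)(C)C)CCl
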